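**Plan**

- Retrosynthetic cuts, in order: the ten O-benzyl groups and a C5–Cl helper on ring A of the upper unit; C3–OH and C4–H (hydroboration of a flav-3-ene); C3=C4 (dehydration of a chroman-4-ol); then, in one operation, O1–C8a and C4–C4a of the upper ring C; the C2–O bond (conjugate borylation of a chalcone); the acyl–C8 bond to the lower unit.
- Enabling feature: ring A of the upper unit carries the ether oxygen O1 and the carbon C4 on adjacent carbons C8a and C4a, and these are the two ends of the chain O1–C2–C3–C4 of ring C. That is the retron of an aryne captured by a 3-hydroxy ketone. C5 of this 5-deoxy ring is free to hold a chlorine that steers the aryne addition.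
- Forward order: the lower unit arrives with rings A, C and B complete (epigallocatechin); its C8 is acylated; the upper ring C is then closed onto a new ring A by aryne annulation; C3=C4 is formed and hydrated in the anti-Markovnikov sense; hydrogenolysis finishes.
- Stereochemistry: lower unit from the chiral pool; upper C2 from ligand-controlled copper borylation; upper C3 and C4 from syn hydroboration on the face opposite the C2 aryl group.

Key step: step 9

Assumption: the Josiphos antipode named in step 8 is taken to give the (3S) carbinol by analogy with simple chalcones; if the opposite sense is found, the mirror-image ligand is used.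

**Route**

Step 1
Reactants: 1 4-(benzyloxy)phenol
Product: 2 4-(benzyloxy)-2-chlorophenol
Conditions: SO2Cl2 (1.05 equiv), n-Bu2NH (cat.), toluene, 0 °C → rt
Reagents that add atoms: sulfuryl chloride ClS(Cl)(=O)=O
Why: Electrophilic aromatic chlorination; the free hydroxyl is the stronger ortho director and the para position is blocked, so one chlorine should enter ortho to OH.

Step 2
Reactants: 2 4-(benzyloxy)-2-chlorophenol
Product: 3 4-(benzyloxy)-2-bromo-6-chlorophenol
Conditions: NBS (1.05 equiv), i-Pr2NH (cat.), CH2Cl2, 0 °C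
Reagents that add atoms: N-bromosuccinimide O=C1CCC(=O)N1Br
Why: Amine-mediated ortho-selective electrophilic bromination of a phenol fills the remaining position ortho to OH.

Step 3
Reactants: 3 4-(benzyloxy)-2-bromo-6-chlorophenol
Product: 6 4-(benzyloxy)-2-chloro-6-(trimethylsilyl)phenyl trifluoromethanesulfonate, via aryl trimethylsilyl ether 4 (not isolated), via lithium 2-silylphenoxide 5 (not isolated)
Conditions: HMDS, THF, 65 °C, evaporate; n-BuLi, THF, −78 °C; Tf2O, −78 → 0 °C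
Reagents that add atoms: hexamethyldisilazane C[Si](C)(C)N[Si](C)(C)C; trifluoromethanesulfonic anhydride O=S(=O)(OS(=O)(=O)C(F)(F)F)C(F)(F)F
Why: O-silylation, bromine–lithium exchange (chlorine is inert at −78 °C), retro-Brook 1,3-silyl shift from O to C and triflation of the phenoxide, the standard entry to ortho-silylaryl triflate aryne precursors.

Step 4
Reactants: 7 (−)-epigallocatechin
Product: 9 (2R,3R)-3,5,7-tris(benzyloxy)-2-[3,4,5-tris(benzyloxy)phenyl]chromane, via pentabenzyl ether 8 (not isolated)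
Conditions: BnBr, K2CO3, DMF, rt; then NaH, BnBr, 0 °C → rt
Reagents that add atoms: benzyl bromide BrCc1ccccc1
Why: Williamson etherification, in which carbonate alkylates the five phenols and hydride then the secondary alcohol; no stereocenter is touched.

Step 5
Reactants: 9 (2R,3R)-3,5,7-tris(benzyloxy)-2-[3,4,5-tris(benzyloxy)phenyl]chromane
Product: 10 (2R,3R)-3,5,7-tris(benzyloxy)-8-bromo-2-[3,4,5-tris(benzyloxy)phenyl]chromane
Conditions: NBS (1.0 equiv), CH2Cl2, −78 → 0 °C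
Reagents that add atoms: N-bromosuccinimide O=C1CCC(=O)N1Br
Why: Electrophilic aromatic bromination of the phloroglucinol-type ring A, which in perbenzylated flavan-3-ols is known to take place at C8.

Step 6
Reactants: 11 3,4,5-tris(benzyloxy)benzaldehyde
Product: 12 (E)-N-methoxy-N-methyl-3-[3,4,5-tris(benzyloxy)phenyl]prop-2-enamide
Conditions: (EtO)2P(O)CH2C(O)N(OMe)Me, NaH, THF, 0 °C → rt
Reagents that add atoms: diethyl [2-[methoxy(methyl)amino]-2-oxoethyl]phosphonate CCOP(=O)(OCC)CC(=O)N(C)OC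
Why: Horner–Wadsworth–Emmons olefination with a stabilized phosphonate should give the E-configured enamide.

Step 7
Reactants: 10 (2R,3R)-3,5,7-tris(benzyloxy)-8-bromo-2-[3,4,5-tris(benzyloxy)phenyl]chromane; 12 (E)-N-methoxy-N-methyl-3-[3,4,5-tris(benzyloxy)phenyl]prop-2-enamide
Product: 14 (E)-1-[(2R,3R)-3,5,7-tris(benzyloxy)-2-(3,4,5-tris(benzyloxy)phenyl)chroman-8-yl]-3-[3,4,5-tris(benzyloxy)phenyl]prop-2-en-1-one, via 8-lithio arene 13 (not isolated)
Conditions: n-BuLi, THF, −78 °C; then 12, −78 → 0 °C; 1 M HCl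
Reagents that add atoms: none
Why: Bromine–lithium exchange and Weinreb ketone synthesis; the chelated tetrahedral adduct prevents over-addition and the vinylic amide offers no acidic α-hydrogen to the hindered aryllithium.

Step 8
Reactants: 14 (E)-1-[(2R,3R)-3,5,7-tris(benzyloxy)-2-(3,4,5-tris(benzyloxy)phenyl)chroman-8-yl]-3-[3,4,5-tris(benzyloxy)phenyl]prop-2-en-1-one
Product: 16 (3S)-3-hydroxy-3-[3,4,5-tris(benzyloxy)phenyl]-1-[(2R,3R)-3,5,7-tris(benzyloxy)-2-(3,4,5-tris(benzyloxy)phenyl)chroman-8-yl]propan-1-one, via β-boryl ketone 15 (not isolated)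
Conditions: CuCl (5 mol %), (R)-1-[(S)-2-(diphenylphosphino)ferrocenyl]ethyldicyclohexylphosphine (6 mol %), NaOtBu (10 mol %), B2pin2, MeOH, THF, rt; then 30% H2O2, pH 7 phosphate buffer, 0 °C
Reagents that add atoms: hydrogen peroxide OO (the carbinol oxygen); bis(pinacolato)diboron CC1(C)OB(OC1(C)C)B1OC(C)(C)C(C)(C)O1 (boron of 15 only)
Why: Copper-catalysed asymmetric conjugate borylation, in which the ligand-bound boryl-copper adds to the β-carbon, followed by stereoretentive C–B oxidation sets the carbinol center that becomes C2 of the upper unit.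

Step 9
Reactants: 16 (3S)-3-hydroxy-3-[3,4,5-tris(benzyloxy)phenyl]-1-[(2R,3R)-3,5,7-tris(benzyloxy)-2-(3,4,5-tris(benzyloxy)phenyl)chroman-8-yl]propan-1-one; 6 4-(benzyloxy)-2-chloro-6-(trimethylsilyl)phenyl trifluoromethanesulfonate
Product: 19 (2S,4RS)-7-(benzyloxy)-5-chloro-2-[3,4,5-tris(benzyloxy)phenyl]-4-[(2R,3R)-3,5,7-tris(benzyloxy)-2-(3,4,5-tris(benzyloxy)phenyl)chroman-8-yl]chroman-4-ol, via 5-(benzyloxy)-3-chlorobenzyne 17 (not isolated), via ortho-potassio aryl ether 18 (not isolated)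
Conditions: KF, 18-crown-6, THF, 0 °C → rt, 6 (1.8 equiv) added slowly
Reagents that add atoms: none
Why: Proposed new method: fluoride releases aryne 17 from 6, the fluoride-bound C2 hydroxyl of 16 adds to the aryne carbon remote from chlorine, and the aryl anion 18 so formed adds to the C4 ketone, so that O1–C8a and C4–C4a form in one operation and the upper ring C closes onto ring A. The closest known reaction type is the aryne annulation of phenoxide or sulfonamide nucleophiles that carry a carbonyl trap (salicylates and ortho-hydroxyaryl ketones to xanthones and xanthenols, N-sulfonyl β-amino ketones to dihydroquinolines); an aliphatic aldol-type hydroxyl has not been used in this role. The six-membered ring closes by 6-exo-trig attack of the aryl carbanion on the carbonyl carbon. The new stereocenter C4 is not controlled and need not be, since step 10 erases it, while C2 keeps its configuration because its C–O bond is never broken. The step needs regioselective addition (oxygen meta and carbon para to the benzyloxy group), which the C5 chlorine should secure by inductive distortion of the aryne (attack at the distal carbon, carbanion next to C–Cl), and it needs O-arylation to outrun retro-aldol cleavage and dehydration of 16, which the weakly basic, non-protic fluoride medium and the slow addition of 6 are meant to secure. Chlorine is chosen over bromine because an ortho-chloro aryl anion expels halide far more slowly than it can cyclize.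

Step 10
Reactants: 19 (2S,4RS)-7-(benzyloxy)-5-chloro-2-[3,4,5-tris(benzyloxy)phenyl]-4-[(2R,3R)-3,5,7-tris(benzyloxy)-2-(3,4,5-tris(benzyloxy)phenyl)chroman-8-yl]chroman-4-ol
Product: 20 (2S)-7-(benzyloxy)-5-chloro-2-[3,4,5-tris(benzyloxy)phenyl]-4-[(2R,3R)-3,5,7-tris(benzyloxy)-2-(3,4,5-tris(benzyloxy)phenyl)chroman-8-yl]-2H-chromene
Conditions: PPTS (10 mol %), 4 Å MS, toluene, 50 °C, dark
Reagents that add atoms: none
Why: Acid-catalysed E1 dehydration; the tertiary, doubly benzylic C4 alcohol should ionize far more readily than the C2–O1 bond, and loss of H3 gives the flav-3-ene from both C4 epimers with C2 untouched.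

Step 11
Reactants: 20 (2S)-7-(benzyloxy)-5-chloro-2-[3,4,5-tris(benzyloxy)phenyl]-4-[(2R,3R)-3,5,7-tris(benzyloxy)-2-(3,4,5-tris(benzyloxy)phenyl)chroman-8-yl]-2H-chromene
Product: 22 (2R,3S,4R)-7-(benzyloxy)-5-chloro-2-[3,4,5-tris(benzyloxy)phenyl]-4-[(2R,3R)-3,5,7-tris(benzyloxy)-2-(3,4,5-tris(benzyloxy)phenyl)chroman-8-yl]chroman-3-ol, via C3 alkylborane 21 (not isolated)
Conditions: BH3·THF, THF, 0 °C → rt; then 3 M NaOH, 30% H2O2, 0 °C
Reagents that add atoms: hydrogen peroxide OO (the C3 oxygen); borane–tetrahydrofuran B.C1CCOC1 (boron of 21 only)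
Why: Hydroboration–oxidation; borane should add syn from the face opposite the C2 aryl group with boron at the less substituted C3 and hydrogen at the diaryl-substituted C4, and oxidation with retention then gives the 2,3-trans-3,4-trans alcohol.

Step 12
Reactants: 22 (2R,3S,4R)-7-(benzyloxy)-5-chloro-2-[3,4,5-tris(benzyloxy)phenyl]-4-[(2R,3R)-3,5,7-tris(benzyloxy)-2-(3,4,5-tris(benzyloxy)phenyl)chroman-8-yl]chroman-3-ol
Product: 23 robinetinidol-(4α→8)-epigallocatechin (CNP0275321.3)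
Conditions: H2 (1–3 atm), Pd(OH)2/C, NaOAc, THF/MeOH, rt
Reagents that add atoms: none
Why: Heterogeneous palladium-catalysed hydrogenolysis should cleave the ten benzyl ethers and, with acetate as HCl scavenger, the aryl C–Cl bond, leaving the five stereocenters untouched.

**Compound list**

1 | 4-(benzyloxy)phenol | Oc1ccc(OCc2ccccc2)cc1 | starting material
2 | 4-(benzyloxy)-2-chlorophenol | Oc1ccc(OCc2ccccc2)cc1Cl | intermediate
3 | 4-(benzyloxy)-2-bromo-6-chlorophenol | Oc1c(Br)cc(OCc2ccccc2)cc1Cl | intermediate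
4 | [4-(benzyloxy)-2-bromo-6-chlorophenoxy]trimethylsilane (not isolated) | C[Si](C)(C)Oc1c(Br)cc(OCc2ccccc2)cc1Cl | intermediate
5 | lithium 4-(benzyloxy)-2-chloro-6-(trimethylsilyl)phenoxide (not isolated) | [Li+].[O-]c1c(Cl)cc(OCc2ccccc2)cc1[Si](C)(C)C | intermediate
6 | 4-(benzyloxy)-2-chloro-6-(trimethylsilyl)phenyl trifluoromethanesulfonate | C[Si](C)(C)c1cc(OCc2ccccc2)cc(Cl)c1OS(=O)(=O)C(F)(F)F | intermediate
7 | (−)-epigallocatechin, (2R,3R)-2-(3,4,5-trihydroxyphenyl)chromane-3,5,7-triol | Oc1cc(O)c2c(c1)O[C@H](c1cc(O)c(O)c(O)c1)[C@H](O)C2 | starting material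
8 | (2R,3R)-5,7-bis(benzyloxy)-2-[3,4,5-tris(benzyloxy)phenyl]chroman-3-ol (not isolated) | c5c(OCc4ccccc4)cc(OCc4ccccc4)c6c5O[C@H](c7cc(OCc4ccccc4)c(OCc4ccccc4)c(OCc4ccccc4)c7)[C@H](O)C6 | intermediate
9 | (2R,3R)-3,5,7-tris(benzyloxy)-2-[3,4,5-tris(benzyloxy)phenyl]chromane | c5c(OCc4ccccc4)cc(OCc4ccccc4)c6c5O[C@H](c7cc(OCc4ccccc4)c(OCc4ccccc4)c(OCc4ccccc4)c7)[C@H](OCc4ccccc4)C6 | intermediate
10 | (2R,3R)-3,5,7-tris(benzyloxy)-8-bromo-2-[3,4,5-tris(benzyloxy)phenyl]chromane | Brc5c(OCc4ccccc4)cc(OCc4ccccc4)c6c5O[C@H](c7cc(OCc4ccccc4)c(OCc4ccccc4)c(OCc4ccccc4)c7)[C@H](OCc4ccccc4)C6 | intermediate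
11 | 3,4,5-tris(benzyloxy)benzaldehyde | O=Cc1cc(OCc2ccccc2)c(OCc2ccccc2)c(OCc2ccccc2)c1 | starting material
12 | (E)-N-methoxy-N-methyl-3-[3,4,5-tris(benzyloxy)phenyl]prop-2-enamide | CON(C)C(=O)/C=C/c1cc(OCc2ccccc2)c(OCc2ccccc2)c(OCc2ccccc2)c1 | intermediate
13 | 8-lithio derivative of 9 (not isolated) | [Li]c5c(OCc4ccccc4)cc(OCc4ccccc4)c6c5O[C@H](c7cc(OCc4ccccc4)c(OCc4ccccc4)c(OCc4ccccc4)c7)[C@H](OCc4ccccc4)C6 | intermediate
14 | (E)-1-[(2R,3R)-3,5,7-tris(benzyloxy)-2-(3,4,5-tris(benzyloxy)phenyl)chroman-8-yl]-3-[3,4,5-tris(benzyloxy)phenyl]prop-2-en-1-one | O=C(/C=C/c3cc(OCc4ccccc4)c(OCc4ccccc4)c(OCc4ccccc4)c3)c5c(OCc4ccccc4)cc(OCc4ccccc4)c6c5O[C@H](c7cc(OCc4ccccc4)c(OCc4ccccc4)c(OCc4ccccc4)c7)[C@H](OCc4ccccc4)C6 | intermediate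
15 | (3S)-3-(4,4,5,5-tetramethyl-1,3,2-dioxaborolan-2-yl) analogue of 16 (not isolated) | CC1(C)OB(OC1(C)C)[C@H](c3cc(OCc4ccccc4)c(OCc4ccccc4)c(OCc4ccccc4)c3)CC(=O)c5c(OCc4ccccc4)cc(OCc4ccccc4)c6c5O[C@H](c7cc(OCc4ccccc4)c(OCc4ccccc4)c(OCc4ccccc4)c7)[C@H](OCc4ccccc4)C6 | intermediate
16 | (3S)-3-hydroxy-3-[3,4,5-tris(benzyloxy)phenyl]-1-[(2R,3R)-3,5,7-tris(benzyloxy)-2-(3,4,5-tris(benzyloxy)phenyl)chroman-8-yl]propan-1-one | O[C@H](c3cc(OCc4ccccc4)c(OCc4ccccc4)c(OCc4ccccc4)c3)CC(=O)c5c(OCc4ccccc4)cc(OCc4ccccc4)c6c5O[C@H](c7cc(OCc4ccccc4)c(OCc4ccccc4)c(OCc4ccccc4)c7)[C@H](OCc4ccccc4)C6 | intermediate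
17 | 5-(benzyloxy)-3-chlorobenzyne (not isolated) | ClC1=CC(OCc2ccccc2)=CC#C1 | intermediate
18 | potassium salt of the ortho-metallated O-aryl ether of 16, carbanion at the carbon between C–O and C–Cl (not isolated) | [K+].Clc1cc(OCc4ccccc4)cc(O[C@H](c3cc(OCc4ccccc4)c(OCc4ccccc4)c(OCc4ccccc4)c3)CC(=O)c5c(OCc4ccccc4)cc(OCc4ccccc4)c6c5O[C@H](c7cc(OCc4ccccc4)c(OCc4ccccc4)c(OCc4ccccc4)c7)[C@H](OCc4ccccc4)C6)[c-]1 | intermediate
19 | (2S,4RS)-7-(benzyloxy)-5-chloro-2-[3,4,5-tris(benzyloxy)phenyl]-4-[(2R,3R)-3,5,7-tris(benzyloxy)-2-(3,4,5-tris(benzyloxy)phenyl)chroman-8-yl]chroman-4-ol, both C4 epimers | O(Cc4ccccc4)c1cc(Cl)c2c(c1)O[C@H](c3cc(OCc4ccccc4)c(OCc4ccccc4)c(OCc4ccccc4)c3)CC2(O)c5c(OCc4ccccc4)cc(OCc4ccccc4)c6c5O[C@H](c7cc(OCc4ccccc4)c(OCc4ccccc4)c(OCc4ccccc4)c7)[C@H](OCc4ccccc4)C6 | intermediate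
20 | (2S)-7-(benzyloxy)-5-chloro-2-[3,4,5-tris(benzyloxy)phenyl]-4-[(2R,3R)-3,5,7-tris(benzyloxy)-2-(3,4,5-tris(benzyloxy)phenyl)chroman-8-yl]-2H-chromene | O(Cc4ccccc4)c1cc(Cl)c2c(c1)O[C@H](c3cc(OCc4ccccc4)c(OCc4ccccc4)c(OCc4ccccc4)c3)C=C2c5c(OCc4ccccc4)cc(OCc4ccccc4)c6c5O[C@H](c7cc(OCc4ccccc4)c(OCc4ccccc4)c(OCc4ccccc4)c7)[C@H](OCc4ccccc4)C6 | intermediate
21 | C3 alkylborane from 20, drawn as the monoalkylborane, boron trans to both aryl groups (not isolated) | O(Cc4ccccc4)c1cc(Cl)c2c(c1)O[C@H](c3cc(OCc4ccccc4)c(OCc4ccccc4)c(OCc4ccccc4)c3)[C@@H](B)[C@@H]2c5c(OCc4ccccc4)cc(OCc4ccccc4)c6c5O[C@H](c7cc(OCc4ccccc4)c(OCc4ccccc4)c(OCc4ccccc4)c7)[C@H](OCc4ccccc4)C6 | intermediate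
22 | (2R,3S,4R)-7-(benzyloxy)-5-chloro-2-[3,4,5-tris(benzyloxy)phenyl]-4-[(2R,3R)-3,5,7-tris(benzyloxy)-2-(3,4,5-tris(benzyloxy)phenyl)chroman-8-yl]chroman-3-ol, 2,3-trans-3,4-trans (same spatial arrangement as 23; the C4 descriptor differs only because chlorine changes the priorities) | O(Cc4ccccc4)c1cc(Cl)c2c(c1)O[C@H](c3cc(OCc4ccccc4)c(OCc4ccccc4)c(OCc4ccccc4)c3)[C@@H](O)[C@@H]2c5c(OCc4ccccc4)cc(OCc4ccccc4)c6c5O[C@H](c7cc(OCc4ccccc4)c(OCc4ccccc4)c(OCc4ccccc4)c7)[C@H](OCc4ccccc4)C6 | intermediate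
23 | robinetinidol-(4α→8)-epigallocatechin, upper unit (2R,3S,4S), lower unit (2R,3R) | Oc1ccc2c(c1)O[C@H](c1cc(O)c(O)c(O)c1)[C@@H](O)[C@@H]2c1c(O)cc(O)c2c1O[C@H](c1cc(O)c(O)c(O)c1)[C@H](O)C2 | target

**Totals**

Total step count: 12. Longest linear sequence: 8 steps (7 → 9 → 10 → 14 → 16 → 19 → 20 → 22 → 23).

**Steps most likely to fail**

Step 9 (Proposed new method). Retro-aldol cleavage or dehydration of 16 under fluoride may outrun O-arylation, or the aryl anion may be protonated before it closes onto the hindered ketone. The fallback uses known chemistry, gives up the annulation and forms the C4–C8 bond last. Commercial (+)-dihydrorobinetin is benzylated on its four phenols (BnBr, K2CO3, DMF) to (2R,3R)-7-(benzyloxy)-3-hydroxy-2-[3,4,5-tris(benzyloxy)phenyl]chroman-4-one F1. NaBH4 (THF/EtOH, 0 °C) reduces the ketone to the 2,3-trans-3,4-trans flavan-3,4-diol F2. Ionization of the C4 hydroxyl of F2 with BF3·OEt2 (CH2Cl2, −78 → −20 °C) in the presence of an excess of 9 should give the chlorine-free decabenzyl ether F3, the arene entering through its C8 and trans to the C3 hydroxyl of the flavan-4-yl cation. Hydrogenolysis of F3 under the conditions of step 12 gives 23. The fallback sets out from 9 and comes back at 23.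

Step 11. Borane may add slowly to the hindered trisubstituted alkene, may add from the face of the C2 aryl group, or the C3 borane may undergo β-elimination toward O1.

Step 12. Hydrodechlorination at the hindered C5 position may stay incomplete, or chloride may poison the catalyst before all ten benzyl ethers are cleaved. The fallback separates the two events and moves the C–Cl reduction onto the free phenol. Neutral hydrogenolysis (H2, Pd/C, EtOAc/MeOH) removes only the benzyl groups and gives the 5-chloro undecaol F4. Transfer hydrogenolysis of this chlorophenol (Pd/C, HCO2NH4, MeOH, 40 °C) then removes chlorine and gives 23. The fallback sets out from 22 and comes back at 23.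

**Further compounds**

F1 | step 9 | (2R,3R)-7-(benzyloxy)-3-hydroxy-2-[3,4,5-tris(benzyloxy)phenyl]chroman-4-one | O(Cc4ccccc4)c1ccc2c(c1)O[C@H](c3cc(OCc4ccccc4)c(OCc4ccccc4)c(OCc4ccccc4)c3)[C@@H](O)C2=O
F2 | step 9 | (2R,3S,4R)-7-(benzyloxy)-2-[3,4,5-tris(benzyloxy)phenyl]chromane-3,4-diol | O(Cc4ccccc4)c1ccc2c(c1)O[C@H](c3cc(OCc4ccccc4)c(OCc4ccccc4)c(OCc4ccccc4)c3)[C@@H](O)[C@@H]2O
F3 | step 9 | (2R,3S,4S)-7-(benzyloxy)-2-[3,4,5-tris(benzyloxy)phenyl]-4-[(2R,3R)-3,5,7-tris(benzyloxy)-2-(3,4,5-tris(benzyloxy)phenyl)chroman-8-yl]chroman-3-ol | O(Cc4ccccc4)c1ccc2c(c1)O[C@H](c3cc(OCc4ccccc4)c(OCc4ccccc4)c(OCc4ccccc4)c3)[C@@H](O)[C@@H]2c5c(OCc4ccccc4)cc(OCc4ccccc4)c6c5O[C@H](c7cc(OCc4ccccc4)c(OCc4ccccc4)c(OCc4ccccc4)c7)[C@H](OCc4ccccc4)C6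
F4 | step 12 | 5-chloro derivative of 23 (chlorine on ring A of the upper unit) | Oc1cc(Cl)c2c(c1)O[C@H](c1cc(O)c(O)c(O)c1)[C@@H](O)[C@@H]2c1c(O)cc(O)c2c1O[C@H](c1cc(O)c(O)c(O)c1)[C@H](O)C2
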